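**Retrosynthetic overview**
1. The target phenol is unmasked from its methyl ether. The hydrogen at C4 replaces an amino group (diazonium reduction) after that amine has directed bromine to C3 and C5; the amine comes from a nitro group.
2. Feature used: in ring A the hydroxyl carbon C1 lies between C2 (O-aryl) and C6 as a ketone carbon lies between two α-carbons, and the only ring hydrogen, at C4 para to the hydroxyl, marks the seat of a removable nitro director (C3, C5, C6 carry Br; ring B is C1′–O, C2′–Br).
3. Key disconnection: the C2–C3 and C5–C6 bonds of ring A, a (3+3) double aldol benzannulation of 1-(2-bromophenoxy)propan-2-one (C6–C1–C2) with sodium nitromalonaldehyde (C3–C4–C5), giving 2-(2-bromophenoxy)-4-nitrophenol.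
4. Ring order: ring B is bought as 2-bromophenol and joined to the future C2 by SN2 at an sp3 carbon. Ring A is the only ring built (step 3); it is then brominated at C6 (phenol-directed) and at C3 and C5 (aniline-directed).

Key step: step 3

Remark: sodium nitromalonaldehyde is an impact-sensitive, thermally unstable salt; it is assumed to be made and used as the moist monohydrate on a limited scale. The target has no stereocentres.

**Step 1**
Reactants: 1 2-bromophenol; 2 chloroacetone
Product: 3 1-(2-bromophenoxy)propan-2-one
Conditions: K2CO3, KI (cat.), acetone, reflux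
Reagents that add atoms: none
Why: Williamson ether synthesis, in which the phenoxide of 1 displaces chloride from the primary α-chloroketone by SN2 (iodide catalysis by Finkelstein exchange) while the aryl bromide is inert to carbonate.

**Step 2**
Reactants: 4 mucobromic acid
Product: 5 sodium nitromalonaldehyde monohydrate, Na[O2NC(CHO)2]·H2O
Conditions: NaNO2 (3.7 equiv), H2O–EtOH, 54 °C; cooled to 0–5 °C, recrystallised from aq. EtOH
Reagents that add atoms: sodium nitrite, [Na+].[O-]N=O; water, O
Why: Established preparation of this salt, in which nitrite replaces the bromide on the carbon next to the formyl group by addition–elimination and hydrolytic loss of the second bromide with decarboxylation unveils the second formyl group, the sodium salt crystallising on cooling.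

**Step 3**
Reactants: 3 1-(2-bromophenoxy)propan-2-one; 5 sodium nitromalonaldehyde monohydrate
Product: 7 2-(2-bromophenoxy)-4-nitrophenol, via sodium 2-(2-bromophenoxy)-4-nitrophenolate 6 (not isolated)
Conditions: 3 added slowly to 5 (1.5 equiv), NaOH, H2O–EtOH, 0 °C → rt, several days; then HCl (aq)
Reagents that add atoms: none
Why: Nitromalonaldehyde–ketone condensation, a (3+3) double aldol benzannulation known for ketones with two enolisable α-carbons: hydroxide reversibly forms the enolates of 3, one α-carbon (the methyl or the aryloxymethylene carbon, whichever reacts first) adds to a formyl group of 5 with loss of water, and the other α-carbon then adds to the remaining formyl group. This second addition is an intramolecular aldol, a 6-exo-trig attack at the formyl carbon, which closes ring A and completes the pair of new bonds C2–C3 and C5–C6; a second dehydration and enolisation of the ring ketone give the aromatic nitrophenolate 6, and this aromatisation draws the reversible aldol steps forward. No stereocentre is formed. There is no regiochemical choice, since both α-carbons of 3 end up in the ring, so the ketone carbon becomes C1 with the aryloxy group ortho and the nitro group para to it. The selectivity needed is cross-condensation over self-aldol of 3, secured because 5 is only an acceptor, is kept in excess, and meets 3 at low concentration through slow addition. The ether link to ring B, made at sp3 carbon in step 1, and the aryl bromide are inert to cold aqueous hydroxide.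

**Step 4**
Reactants: 7 2-(2-bromophenoxy)-4-nitrophenol
Product: 8 2-bromo-6-(2-bromophenoxy)-4-nitrophenol
Conditions: Br2 (1.05 equiv), NaOAc, AcOH, rt
Reagents that add atoms: bromine, BrBr
Why: Electrophilic aromatic bromination, in which the hydroxyl (partly as phenoxide under acetate buffering) directs to its only free ortho position C6, also meta to the nitro group, while ring B, a bromine-deactivated diaryl ether, should react far more slowly with one equivalent of bromine.

**Step 5**
Reactants: 8 2-bromo-6-(2-bromophenoxy)-4-nitrophenol
Product: 9 1-bromo-3-(2-bromophenoxy)-2-methoxy-5-nitrobenzene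
Conditions: MeI, K2CO3, DMF, 40 °C
Reagents that add atoms: iodomethane, CI
Why: Williamson O-methylation, in which the acidic nitrophenol is fully deprotonated by carbonate and the phenoxide attacks iodomethane by SN2 in a dipolar aprotic solvent, capping the oxygen before ring A is made electron-rich.

**Step 6**
Reactants: 9 1-bromo-3-(2-bromophenoxy)-2-methoxy-5-nitrobenzene
Product: 10 3-bromo-5-(2-bromophenoxy)-4-methoxyaniline
Conditions: Fe powder, AcOH, EtOH, 70 °C
Reagents that add atoms: none
Why: Béchamp-type dissolving-metal reduction, in which iron in acetic acid reduces the nitro group by stepwise electron and proton transfer and, unlike catalytic hydrogenation, leaves the aryl bromides and the diaryl ether intact.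

**Step 7**
Reactants: 10 3-bromo-5-(2-bromophenoxy)-4-methoxyaniline
Product: 11 2,3,6-tribromo-5-(2-bromophenoxy)-4-methoxyaniline
Conditions: NBS (2.05 equiv), MeCN, 0 °C → rt
Reagents that add atoms: N-bromosuccinimide, O=C1CCC(=O)N1Br
Why: Electrophilic aromatic bromination, in which the amino group directs to its two ortho positions C3 and C5 (the para position carries the methoxy group), filling ring A, which is far more nucleophilic than ring B so that two equivalents of reagent should stop there.

**Step 8**
Reactants: 11 2,3,6-tribromo-5-(2-bromophenoxy)-4-methoxyaniline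
Product: 13 1,2,5-tribromo-4-(2-bromophenoxy)-3-methoxybenzene, via arenediazonium hydrogen sulfate 12 (not isolated)
Conditions: NaNO2, H2SO4, AcOH, 0–5 °C; then H3PO2 (50% aq), 0 °C → rt
Reagents that add atoms: none
Why: Diazotisation followed by hydrodediazoniation, in which nitrosylsulfuric acid diazotises the weakly basic 2,6-dibromoaniline and hypophosphorous acid reduces the diazonium ion through an aryl radical chain to place hydrogen at C4, the chloride-free medium avoiding displacement of the ortho bromides.

**Step 9**
Reactants: 13 1,2,5-tribromo-4-(2-bromophenoxy)-3-methoxybenzene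
Product: 15 2,3,5-tribromo-6-(2-bromophenoxy)phenol, via aryloxydibromoborane 14 (not isolated)
Conditions: BBr3, CH2Cl2, −78 °C → rt; then H2O
Reagents that add atoms: none
Why: Lewis acid ether cleavage, in which BBr3 coordinates the methoxy oxygen and bromide attacks the methyl carbon by SN2 (the diaryl ether offers no sp3 carbon), and water hydrolyses the boron aryloxide to the phenol.

**Compound list**
1 | 2-bromophenol | Oc1ccccc1Br | starting material
2 | chloroacetone | CC(=O)CCl | starting material
3 | 1-(2-bromophenoxy)propan-2-one | CC(=O)COc1ccccc1Br | intermediate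
4 | mucobromic acid, (Z)-2,3-dibromo-4-oxobut-2-enoic acid | OC(=O)/C(Br)=C(Br)\C=O | starting material
5 | sodium nitromalonaldehyde monohydrate | [Na+].O=C[C-](C=O)[N+](=O)[O-].O | intermediate
6 | sodium 2-(2-bromophenoxy)-4-nitrophenolate | [Na+].[O-]c1ccc(cc1Oc1ccccc1Br)[N+](=O)[O-] | intermediate
7 | 2-(2-bromophenoxy)-4-nitrophenol | Oc1ccc(cc1Oc1ccccc1Br)[N+](=O)[O-] | intermediate
8 | 2-bromo-6-(2-bromophenoxy)-4-nitrophenol | Oc1c(Br)cc(cc1Oc1ccccc1Br)[N+](=O)[O-] | intermediate
9 | 1-bromo-3-(2-bromophenoxy)-2-methoxy-5-nitrobenzene | COc1c(Br)cc(cc1Oc1ccccc1Br)[N+](=O)[O-] | intermediate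
10 | 3-bromo-5-(2-bromophenoxy)-4-methoxyaniline | COc1c(Br)cc(N)cc1Oc1ccccc1Br | intermediate
11 | 2,3,6-tribromo-5-(2-bromophenoxy)-4-methoxyaniline | COc1c(Br)c(Br)c(N)c(Br)c1Oc1ccccc1Br | intermediate
12 | 2,3,6-tribromo-5-(2-bromophenoxy)-4-methoxybenzenediazonium hydrogen sulfate | COc1c(Br)c(Br)c([N+]#N)c(Br)c1Oc1ccccc1Br.OS(=O)(=O)[O-] | intermediate
13 | 1,2,5-tribromo-4-(2-bromophenoxy)-3-methoxybenzene | COc1c(Br)c(Br)cc(Br)c1Oc1ccccc1Br | intermediate
14 | dibromo[2,3,5-tribromo-6-(2-bromophenoxy)phenoxy]borane | BrB(Br)Oc1c(Br)c(Br)cc(Br)c1Oc1ccccc1Br | intermediate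
15 | 2,3,5-tribromo-6-(2-bromophenoxy)phenol | Oc1c(Br)c(Br)cc(Br)c1Oc1ccccc1Br | target

**Step count**
Total: 9 steps. Longest linear sequence: 8 steps (steps 1 and 3–9 from 2-bromophenol, or equally steps 2 and 3–9 from mucobromic acid).

**Steps most likely to fail**

Step 3. The aryloxyacetone may condense with itself, or the sequence may stall at the open-chain mono-condensation stage because the nitromalonaldehyde anion is a weak electrophile, so that ring closure and aromatisation do not go to completion. Fallback: setting out from 1, an Ullmann-type diaryl ether coupling with commercial 2-iodo-4-nitroanisole (CuI cat., picolinic acid, K3PO4, DMSO, 90 °C; the aryl iodide should couple in preference to the aryl bromide) would give 2-(2-bromophenoxy)-1-methoxy-4-nitrobenzene F1. Its methoxy group would then be cleaved with BBr3 in CH2Cl2, and the route is rejoined at 7.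

Step 8. Diazotisation of the crowded, weakly basic amine may be incomplete, and the diazonium ion may be lost to hydrolysis or to displacement of an ortho bromide before it is reduced. Fallback: setting out from 11, non-aqueous nitrosation with NOBF4 in MeCN at −30 °C and precipitation with Et2O would give the isolable salt 2,3,6-tribromo-5-(2-bromophenoxy)-4-methoxybenzenediazonium tetrafluoroborate F2. This would be reduced in DMF with catalytic FeSO4 (DMF as hydrogen-atom donor) at rt, returning to the route at 13.

Step 9. Ether cleavage at the doubly flanked methoxy group may be sluggish, and prolonged exposure to the Lewis acid may attack the polybrominated diaryl ether. Fallback: setting out from 8, the phenol would be carried as a sulfonate, so that the final unmasking is a saponification and the aminoarene of the bromination stage is less prone to oxidation. MsCl and Et3N in CH2Cl2 would give 2-bromo-6-(2-bromophenoxy)-4-nitrophenyl methanesulfonate F3. Fe in AcOH–EtOH would give 4-amino-2-bromo-6-(2-bromophenoxy)phenyl methanesulfonate F4. NBS in MeCN would give 4-amino-2,3,5-tribromo-6-(2-bromophenoxy)phenyl methanesulfonate F5. NaNO2 in H2SO4–AcOH would give 2,3,6-tribromo-5-(2-bromophenoxy)-4-(methanesulfonyloxy)benzenediazonium hydrogen sulfate F6, not isolated, which H3PO2 would reduce to 2,3,5-tribromo-6-(2-bromophenoxy)phenyl methanesulfonate F7. KOH in MeOH–H2O at 60 °C, then acid, would release 15.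

**Further compounds**
F1 | step 3 | 2-(2-bromophenoxy)-1-methoxy-4-nitrobenzene | COc1ccc(cc1Oc1ccccc1Br)[N+](=O)[O-]
F2 | step 8 | 2,3,6-tribromo-5-(2-bromophenoxy)-4-methoxybenzenediazonium tetrafluoroborate | COc1c(Br)c(Br)c([N+]#N)c(Br)c1Oc1ccccc1Br.F[B-](F)(F)F
F3 | step 9 | 2-bromo-6-(2-bromophenoxy)-4-nitrophenyl methanesulfonate | CS(=O)(=O)Oc1c(Br)cc(cc1Oc1ccccc1Br)[N+](=O)[O-]
F4 | step 9 | 4-amino-2-bromo-6-(2-bromophenoxy)phenyl methanesulfonate | CS(=O)(=O)Oc1c(Br)cc(N)cc1Oc1ccccc1Br
F5 | step 9 | 4-amino-2,3,5-tribromo-6-(2-bromophenoxy)phenyl methanesulfonate | CS(=O)(=O)Oc1c(Br)c(Br)c(N)c(Br)c1Oc1ccccc1Br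
F6 | step 9 | 2,3,6-tribromo-5-(2-bromophenoxy)-4-(methanesulfonyloxy)benzenediazonium hydrogen sulfate | CS(=O)(=O)Oc1c(Br)c(Br)c([N+]#N)c(Br)c1Oc1ccccc1Br.OS(=O)(=O)[O-]
F7 | step 9 | 2,3,5-tribromo-6-(2-bromophenoxy)phenyl methanesulfonate | CS(=O)(=O)Oc1c(Br)c(Br)cc(Br)c1Oc1ccccc1Br
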